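Ring B, the 2-hydroxyphenyl ring, holds its oxygen on C2' and the chain on the adjacent C1'. This is the C1(=O)/C2(alkyl) pattern of a 2-alkylcyclohex-2-enone, one H2 below the phenol. Everything rests on disconnecting the C1'–C6' bond of ring B. An acyclic 1,5-keto aldehyde, methyl 13,17-dioxoheptadecanoate, closes by intramolecular aldol condensation: C12, the ketone alpha-carbon on the long-chain side, bonds to aldehyde carbon C17. That single operation builds the six-membered ring, sets oxygen and chain ortho, and absorbs one chain carbon. The remote terminus travels as a methyl ester, so after aromatization only hydrolysis and C-acylation of phloroglucinol (ring A) remain, with no phenol protection.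

Key step: step 5

Remark: locants C1–C17 of the keto aldehyde follow its ester name (C1 ester carbon, C13 ketone, C17 aldehyde). They map onto ring B as C12→C1', C13→C2', C14→C3', C15→C4', C16→C5' and C17→C6'.
Remark: the target is achiral. The stereocentres of the transient ozonide and ketol form without control and vanish again, so their SMILES carry no descriptors.
Assumption: phloroglucinol is used in anhydrous form (the dihydrate is dried beforehand), because water deactivates BF3·OEt2.

Step 1
Reactants: 1 12-bromododecanoic acid
Product: 2 methyl 12-bromododecanoate
Conditions: MeOH, H2SO4 (cat.), reflux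
Reagents that add atoms: methanol, SMILES CO
Why: Fischer esterification in excess methanol should be clean because the primary bromide is inert to acidic methanol, and it removes the acidic proton that would destroy the organozinc reagent of step 3.

Step 2
Reactants: 3 cyclopentanone
Product: 4 cyclopent-1-en-1-yl trifluoromethanesulfonate
Conditions: Tf2O, 2,6-di-tert-butyl-4-methylpyridine, CH2Cl2, 0 °C → rt
Reagents that add atoms: trifluoromethanesulfonic anhydride, SMILES O=S(=O)(OS(=O)(=O)C(F)(F)F)C(F)(F)F
Why: Enol triflate formation by O-sulfonylation of the enolizing ketone, with a hindered non-nucleophilic pyridine as proton acceptor, is standard for simple cycloalkanones, and the symmetrical ketone can give only one enol triflate.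

Step 3
Reactants: 2 methyl 12-bromododecanoate; 4 cyclopent-1-en-1-yl trifluoromethanesulfonate
Product: 6 methyl 12-(cyclopent-1-en-1-yl)dodecanoate, via alkylzinc bromide 5 (not isolated)
Conditions: 2, Zn dust, I2 (5 mol%), DMA, 80 °C; then 4, PdCl2(dppf) (3 mol%), DMA/THF, 50 °C
Reagents that add atoms: none
Why: Iodine-activated zinc insertion into the primary C–Br bond followed by Negishi cross-coupling tolerates the ester, the C(sp2)–O bond of 4 fixes the double bond inside the five-membered ring at the chain-bearing carbon (no endocyclic/exocyclic mixture as in a carbinol dehydration), and the wide bite angle of dppf favours reductive elimination over beta-hydride elimination.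

Step 4
Reactants: 6 methyl 12-(cyclopent-1-en-1-yl)dodecanoate
Product: 8 methyl 13,17-dioxoheptadecanoate, via secondary ozonide 7 (not isolated)
Conditions: O3, CH2Cl2, −78 °C; then Me2S, −78 °C → rt
Reagents that add atoms: ozone, SMILES [O-][O+]=O
Why: Ozonolysis by the Criegee mechanism with reductive work-up cleaves the only C=C bond, turning the substituted ring carbon into the C13 ketone and the CH carbon into the C17 aldehyde, while Me2S reduces ozonide 7 without touching the ester or the new carbonyl groups.

Step 5
Reactants: 8 methyl 13,17-dioxoheptadecanoate
Product: 10 methyl 11-(6-oxocyclohex-1-en-1-yl)undecanoate, via ketol 9 (not isolated)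
Conditions: piperidine (0.3 equiv), AcOH (0.3 equiv), toluene, 80 °C, slow addition of 8 to 0.01 M final concentration
Reagents that add atoms: none
Why: Piperidinium acetate equilibrates both carbonyl groups with their enamines and iminium ions; the enamine (or enol) C12=C13 on the long-chain side of the ketone attacks the acid-activated aldehyde carbon C17 through C12 to give ketol 9, which loses water by an E1cB pathway to the conjugated enone while hydrolysis returns the amine. The closest known reaction type is the intramolecular aldol condensation of a 1,5-dicarbonyl compound, that is, the ring-closing half of a Robinson annulation. Ring B closes in the 6-(enolendo)-exo-trig mode, since both carbons of the nucleophilic C12=C13 bond become ring members while the aldehyde C=O stays outside the ring, and this mode is favoured for six-membered rings. The two stereocentres of 9 arise without control and are erased by the dehydration, so the product has none. The step needs site selectivity among the enolizable carbons C12, C14 and C16, which ring size secures, because C14 to C17 or C16 to C13 bonding would give only strained cyclobutanols that revert by retro-aldol cleavage, whereas the C12 pathway is drained irreversibly by dehydration. It also needs ring closure to beat bimolecular condensation of the aldehyde, which slow addition into dilute solution and the mild buffered catalyst secure.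

Step 6
Reactants: 10 methyl 11-(6-oxocyclohex-1-en-1-yl)undecanoate
Product: 12 methyl 11-(2-hydroxyphenyl)undecanoate, via cross-conjugated dienone 11 (not isolated)
Conditions: Pd(O2CCF3)2 (5 mol%), 2-(dimethylamino)pyridine (10 mol%), TsOH·H2O (20 mol%), O2 (1 atm), DMSO, 80 °C
Reagents that add atoms: none
Why: In this palladium-catalysed aerobic dehydrogenation of a cyclohexenone, divalent palladium palladates the ring CH2 next to the carbonyl group through the enol, beta-hydride elimination gives dienone 11, which tautomerizes irreversibly to the phenol, and O2 returns zerovalent palladium to the divalent state, the ester and the saturated chain being inert.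

Step 7
Reactants: 12 methyl 11-(2-hydroxyphenyl)undecanoate
Product: 13 11-(2-hydroxyphenyl)undecanoic acid
Conditions: LiOH, THF/MeOH/H2O, rt; then 1 M HCl
Reagents that add atoms: lithium hydroxide, SMILES [Li+].[OH-]
Why: Saponification (BAc2 hydrolysis) of an unhindered methyl ester is reliable, and the phenolate formed alongside is simply reprotonated on acidification.

Step 8
Reactants: 13 11-(2-hydroxyphenyl)undecanoic acid; 14 phloroglucinol (benzene-1,3,5-triol)
Product: 15 11-(2-hydroxyphenyl)-1-(2,4,6-trihydroxyphenyl)undecan-1-one (target)
Conditions: 14 (2 equiv, anhydrous), BF3·OEt2 (neat), 85 °C; then aq. NaOAc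
Reagents that add atoms: none
Why: Friedel–Crafts C-acylation of phloroglucinol with a free carboxylic acid in BF3·OEt2 is the standard entry to acylphloroglucinols and tolerates free phenols in the acid partner, because ring A with three mutually reinforcing hydroxyl groups is far more nucleophilic than the monohydroxy ring B, its three CH positions are equivalent, and the deactivating first acyl group together with excess 14 suppresses a second acylation.

Compound list
1 | 12-bromododecanoic acid | OC(=O)CCCCCCCCCCCBr | starting material
2 | methyl 12-bromododecanoate | COC(=O)CCCCCCCCCCCBr | intermediate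
3 | cyclopentanone | O=C1CCCC1 | starting material
4 | cyclopent-1-en-1-yl trifluoromethanesulfonate | O=S(=O)(OC1=CCCC1)C(F)(F)F | intermediate
5 | bromo(12-methoxy-12-oxododecyl)zinc, alkylzinc bromide formed in the flask (not isolated) | COC(=O)CCCCCCCCCCC[Zn]Br | intermediate
6 | methyl 12-(cyclopent-1-en-1-yl)dodecanoate | COC(=O)CCCCCCCCCCCC1=CCCC1 | intermediate
7 | methyl 12-(6,7,8-trioxabicyclo[3.2.1]octan-1-yl)dodecanoate, secondary ozonide, racemic (not isolated) | COC(=O)CCCCCCCCCCCC12CCCC(OO1)O2 | intermediate
8 | methyl 13,17-dioxoheptadecanoate, precursor of the key step | COC(=O)CCCCCCCCCCCC(=O)CCCC=O | intermediate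
9 | methyl 11-(2-hydroxy-6-oxocyclohexyl)undecanoate, ketol, mixture of diastereomers (not isolated) | COC(=O)CCCCCCCCCCC1C(O)CCCC1=O | intermediate
10 | methyl 11-(6-oxocyclohex-1-en-1-yl)undecanoate, product of the key step | COC(=O)CCCCCCCCCCC1=CCCCC1=O | intermediate
11 | methyl 11-(6-oxocyclohexa-1,4-dien-1-yl)undecanoate, keto tautomer of the phenol (not isolated) | COC(=O)CCCCCCCCCCC1=CCC=CC1=O | intermediate
12 | methyl 11-(2-hydroxyphenyl)undecanoate | COC(=O)CCCCCCCCCCc1ccccc1O | intermediate
13 | 11-(2-hydroxyphenyl)undecanoic acid | OC(=O)CCCCCCCCCCc1ccccc1O | intermediate
14 | phloroglucinol (benzene-1,3,5-triol) | Oc1cc(O)cc(O)c1 | starting material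
15 | 11-(2-hydroxyphenyl)-1-(2,4,6-trihydroxyphenyl)undecan-1-one | O=C(CCCCCCCCCCc1ccccc1O)c1c(O)cc(O)cc1O | target

Total step count: 8
Longest linear sequence: 7 (steps 1, 3, 4, 5, 6, 7, 8; the branch that starts with step 2 is equally long)

Steps most likely to fail

Step 5 (key step). Condensation between two molecules through the enamine of the unhindered aldehyde end may compete with ring closure and consume the material by oligomerization.
- The fallback sets out from 8 and masks the aldehyde chemoselectively (HC(OMe)3, TsOH cat., MeOH, 0 °C; the ketone reacts far more slowly) as methyl 17,17-dimethoxy-13-oxoheptadecanoate F1.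
- Catalytic TsOH·H2O in wet THF at 60 °C under dilution then releases the aldehyde only slowly. Its stationary concentration stays low, and no amine is present to turn it into a nucleophile.
- The ketone enol closes the same C12–C17 bond through ketol 9, and the acid dehydrates it. This is the known acid-catalysed unmasking and aldol condensation of keto acetals.
- The fallback comes back to the route at 10.

Step 6. The catalyst may aggregate to palladium metal before conversion is complete, or the lipophilic substrate may turn over sluggishly in DMSO.
- The fallback is a stoichiometric, metal-free dehydrogenation in two stages that sets out from 10.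
- Soft enolization at the ring CH2 next to the carbonyl group (TMSOTf, Et3N, CH2Cl2, 0 °C; the ester is untouched) gives methyl 11-{6-[(trimethylsilyl)oxy]cyclohexa-1,5-dien-1-yl}undecanoate F2.
- DDQ (toluene, rt) removes hydride and proton from the two remaining ring CH2 groups to give methyl 11-{2-[(trimethylsilyl)oxy]phenyl}undecanoate F3.
- A work-up with 1 M HCl in THF cleaves the labile aryl silyl ether, and the fallback comes back to the route at 12.

Step 8. O-acylation or self-acylation at the phenol of ring B, a second acylation of ring A, or degradation in the hot Lewis acid may erode the conversion and complicate the isolation of the polar product.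
- The fallback sets out from 13 and replaces the nucleophile with 1,3,5-trimethoxybenzene (COc1cc(OC)cc(OC)c1).
- This arene is acylated by the free acid in P2O5/MeSO3H at rt to 40 °C and gives the easily purified 11-(2-hydroxyphenyl)-1-(2,4,6-trimethoxyphenyl)undecan-1-one F4.
- Exhaustive ether cleavage with excess BBr3 (CH2Cl2, −78 °C → rt, aqueous work-up) then frees the three hydroxyl groups of ring A, and the fallback comes back to the route at 15.

Further compounds
F1 | step 5 | methyl 17,17-dimethoxy-13-oxoheptadecanoate | COC(=O)CCCCCCCCCCCC(=O)CCCC(OC)OC
F2 | step 6 | methyl 11-{6-[(trimethylsilyl)oxy]cyclohexa-1,5-dien-1-yl}undecanoate | COC(=O)CCCCCCCCCCC1=CCCC=C1O[Si](C)(C)C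
F3 | step 6 | methyl 11-{2-[(trimethylsilyl)oxy]phenyl}undecanoate | COC(=O)CCCCCCCCCCc1ccccc1O[Si](C)(C)C
F4 | step 8 | 11-(2-hydroxyphenyl)-1-(2,4,6-trimethoxyphenyl)undecan-1-one | COc1cc(OC)c(C(=O)CCCCCCCCCCc2ccccc2O)c(OC)c1
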